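## The problem

The target 19 is a (2S)-flavanone (chroman-4-one). Ring B is the benzo ring of a 2,2-dimethyl-2H-chromene joined through its C6 to C2. Ring A is fully substituted: hydroxyls at C5 and C7, 3-methylbut-2-enyl (prenyl) groups at C6 and C8, the ring oxygen at C8a and the ketone at C4a. The skeleton is held together by one aryl–C2 bond and the pyranone ring C, so the real difficulty is placing two identical five-carbon chains on the two ring A carbons that lie between oxygens. This must be done without O-alkylation, reverse (1,1-dimethylallyl) attachment, or cyclisation of a chain onto a neighbouring phenol. C2 is the only stereocenter, nothing else in the molecule can direct it, and so it has to be set by a chiral catalyst. Once set it is fragile: it is benzylic, carries the ring oxygen and is β to the ketone, so base, strong acid or long heating can open ring C by a retro-oxa-Michael reaction to the achiral 2'-hydroxychalcone, and reclosure returns racemate. The three electron-rich olefins (two prenyl, one chromene) do not tolerate strong Brønsted or Lewis acids or electrophilic oxidants, and the free phloroglucinol-type phenols are ambident nucleophiles. The feature that opens the way is the alternation of oxygen and carbon around ring A: C6 lies between O5 and O7, C8 between O7 and O1, and the only other carbon ortho to O5 or para to O7 is the quaternary C4a. An allyl group placed on O5 or O7 can therefore only end up on C6 or C8, and because an unsubstituted allyl group is the same from both ends it can afterwards be converted into prenyl by exchanging its terminal CH2 for an isopropylidene unit.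

## Retrosynthesis

**19 to 17 and 18.** The two trisubstituted C=C bonds of the prenyl chains are cut, which leaves the 6,8-diallyl flavanone 17 and two molecules of 2-methylbut-2-ene 18.
- Against neighbouring cuts: direct C-prenylation of a 5,7-dihydroxyflavanone needs base, which opens ring C, and gives O-, C6- and C8-products side by side. Rearrangement of prenyl ethers delivers the reverse-prenyl group after one shift and the normal one only after two, so the outcome depends on the pathway.
- Simplification: 17 lacks the two acid-sensitive trisubstituted olefins.
- Demand on the forward step: a double cross-metathesis must convert both hindered allyl groups and leave the chromene olefin alone.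

**17 to 13.** The C6–CH2 and C8–CH2 bonds are cut and each allyl group is returned to the nearest oxygen, giving the (2S)-5,7-bis(allyloxy)flavanone 13.
- Against neighbouring cuts: Friedel–Crafts allylation or metalation and alkylation of ring A would need acid or strong base next to C2 and would have to choose between C6 and C8. Sigmatropic transfer from oxygen needs neither, and here it cannot choose wrongly.
- Simplification: ring A of 13 carries only two ether groups and two C–H bonds, and the allyl groups have already served as phenol protection through the earlier steps, so no protecting group is added or removed anywhere.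
- Demand on the forward step: both migrations must run to completion, and C2 must survive the temperature.

**13 to 5 and 12.** The C2–aryl bond is cut, giving 5,7-bis(allyloxy)chromone 5 and the chromenylboronic acid 12.
- Against the neighbouring cut at O1–C2 (cyclisation of a 2'-hydroxychalcone): that ring closure is reversible and, without an extra activating group, hard to render enantioselective. Aryl transfer to C2 is an irreversible C–C bond formation in which the catalyst alone decides the configuration.
- Simplification: the cut divides the molecule into two achiral halves of similar size.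
- Demand on the forward step: face-selective conjugate addition to an electron-rich chromone at a temperature and basicity at which the product does not ring-open, without touching the allyl ether olefins.

**5 to 3 to 1 and 2.** Ring C is opened at O1–C2 and C2–C3, with C2 arriving as a one-carbon unit through the enaminone 4. This leads to the acetophenone 3, whose two O–allyl bonds are cut to give 2,4,6-trihydroxyacetophenone 1 and allyl bromide 2.
- The hydroxyl hydrogen-bonded to the acetyl group selects itself as the one left free for ring closure, so no differentiation step is needed.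
- Demand on the forward steps: O- over C-allylation, and a ring closure that tolerates allyl ethers.

**12 to 9 to 8 to 6 and 7.** The C–B bond of 12 is traced to the bromide 9. The pyran ring of 9 is opened by the retro form of a propargyl Claisen cascade to the aryl propargyl ether 8, and its ether bond is cut to give 4-bromophenol 6 and 3-chloro-3-methylbut-1-yne 7.
- The bromine blocks the para position, so the rearrangement can only build the chromene, and it then becomes the handle for boron.

## Roads not taken

**Alternative 1: benzannulation that builds ring A with both prenyl groups in place.** The cut runs through C7–C8, C4a–C8a and C6–C7. In the forward sense the 4-prenyl-3-[2-(trimethylsilyl)ethoxy]cyclobutenone A2 and the prenyl-substituted triisopropylsiloxy alkyne A3 are heated together. Electrocyclic opening to a vinylketene, (2+2) addition to the ynol ether, a second opening and 6π closure would give the pentasubstituted phenol A1, whose single free ring carbon is the future C4a.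
- Merits: the substitution pattern of ring A is fixed by the connectivity of the partners and not by phenol chemistry, the prenyl groups arrive complete so no metathesis is needed, and the two oxygens flanking C4a are differentiated from the outset. In these respects it is better than the chosen plan.
- Weak points: A2 and A3 each need several steps. A1 still lacks C4, C3, C2, ring B and the stereocenter. The acylation at C4a and all later operations would have to be run on a ring carrying two prenyl groups next to oxygen, where acid closes them to chromans.
- Comparison: the chosen plan buys ring A as 1 and reaches 19 in eight steps with no protecting-group operations. What it sets against the regiochemical certainty of A1 is pathway convergence of the allyl shifts, which gives the same certainty for two steps instead of many.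

**Alternative 2: Friedel–Crafts closure of ring C onto the last free ring A carbon.** The cut is C4–C4a. The (S)-3-aryloxy-3-(chromen-6-yl)propanoic acid A5 would be activated with trifluoroacetic anhydride and would acylate C4a of its own aryloxy ring to give the bis-silyl ether A4 of the target.
- Merits: there is only one position to acylate, so no regiochemical question arises, C2 is set earlier in an open-chain compound, and no step after that runs above room temperature. This is a real advantage over the chosen plan, whose stereocenter must survive 180 °C.
- Weak points: the closure releases trifluoroacetic acid in the presence of two prenyl groups ortho to oxygen, the chromene olefin, and an aryl benzylic ether at a carbon carrying a para-alkoxyaryl group. That ether ionises easily, which would racemise C2 or eliminate to the cinnamic acid. A5 itself requires an aryl–oxygen bond to be made with stereochemical fidelity at the same ionisable carbon, a threefold differentiation of the phloroglucinol oxygens, and silyl protection and deprotection.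
- Comparison: the chosen plan sets a neutral medium against the thermal risk and does not introduce the acid-sensitive prenyl olefins until the last step.

**Alternative 3: carbenoid C–H insertion that closes ring C and sets C2 together.** The cut is C2–C3. The aryl diazomethyl ketone A7, which carries the (chromen-6-yl)methyl ether ortho to the diazoacetyl group, would lose N2 on Rh2(PTTL)4 (a divalent rhodium dimer, as the enantiomer that delivers the 2S configuration), and the carbene carbon would insert into one of the two benzylic C–H bonds to give the diacetate A6.
- Merits: one step forms the last skeletal bond, closes ring C and creates the stereocenter under catalyst control, late and at low temperature. On paper this is the most economical way of setting C2.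
- Weak points: the carbenoid is of the acceptor-only type, the most reactive and least selective class. The insertion must close a six-membered ring, whereas attack of the ether oxygen on the carbenoid gives a five-membered oxonium ylide whose 1,2-shift of the benzylic group contracts the ring. Three electron-rich olefins (two prenyl, one chromene) are open to cyclopropanation. Enantiotopic C–H selection by a carbenoid of this type is not reliably high.
- Comparison: the chosen plan sets C2 by a catalytic aryl transfer with direct precedent on chromones, on a substrate whose only competing functionality is two isolated allyl ethers. It pays for this with the thermal step that follows.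

Key step: step 7

Assumption: the (S)-configured biaryl bisphosphine is taken to deliver the aryl group to the face of the chromone that gives the (2S)-flavanone. This is the same face, by geometry, on which ligands of this family give the (S)-ketone from 2-cyclohexenone. If the sense proves opposite, the (R)-ligand is used and nothing else changes.

## Route

Step 1
Reactants: 1 2,4,6-trihydroxyacetophenone; 2 allyl bromide
Product: 3 1-[2-hydroxy-4,6-bis(prop-2-en-1-yloxy)phenyl]ethan-1-one
Conditions: 2 (2.1 equiv), K2CO3 (2.2 equiv), acetone, reflux
Reagents that add atoms: none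
Why: Williamson etherification of the phenoxides; the hydroxyl that is hydrogen-bonded to the acetyl carbonyl is the least nucleophilic, so with two equivalents of halide the 4-oxygen and one ortho oxygen are etherified and the chelated OH remains for the later ring closure.

Step 2
Reactants: 3 1-[2-hydroxy-4,6-bis(prop-2-en-1-yloxy)phenyl]ethan-1-one
Product: 5 5,7-bis(prop-2-en-1-yloxy)-4H-chromen-4-one, via enaminone 4 (not isolated)
Conditions: Me2NCH(OMe)2 (3 equiv), toluene, 95 °C; evaporate; conc. HCl, CH2Cl2, 40 °C
Reagents that add atoms: N,N-dimethylformamide dimethyl acetal, COC(OC)N(C)C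
Why: Condensation of the methyl ketone with the amide acetal gives the (E)-enaminone 4; acid then promotes conjugate addition of the free ortho hydroxyl and loss of dimethylamine (addition–elimination), which is the standard enaminone route to 3-unsubstituted chromones, and allyl aryl ethers tolerate this brief acid treatment.

Step 3
Reactants: 6 4-bromophenol; 7 3-chloro-3-methylbut-1-yne
Product: 8 1-bromo-4-[(2-methylbut-3-yn-2-yl)oxy]benzene
Conditions: K2CO3, KI (cat.), CuI (cat.), acetone, 60 °C
Reagents that add atoms: none
Why: Copper-assisted propargylic substitution of a tertiary propargylic chloride by a phenoxide, the usual entry to aryl 1,1-dimethylpropargyl ethers; the reaction passes through a copper acetylide-derived electrophile, so the tertiary centre is not a hindrance.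

Step 4
Reactants: 8 1-bromo-4-[(2-methylbut-3-yn-2-yl)oxy]benzene
Product: 9 6-bromo-2,2-dimethyl-2H-chromene
Conditions: PhNEt2, 190 °C
Reagents that add atoms: none
Why: Aromatic propargyl Claisen rearrangement: a (3,3) shift to the ortho-allenyl dienone, enolisation, 1,5-hydrogen shift to the ortho-quinone methide and oxa-6π electrocyclisation give the chromene; the two ortho positions are equivalent and bromine blocks the para position, so a single product is expected.

Step 5
Reactants: 9 6-bromo-2,2-dimethyl-2H-chromene
Product: 12 (2,2-dimethyl-2H-chromen-6-yl)boronic acid, via aryllithium 10 (not isolated), via lithium aryl(triisopropoxy)borate 11 (not isolated)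
Conditions: n-BuLi (1.1 equiv), THF, −78 °C; B(OiPr)3, −78 °C to rt; 1 M HCl, 0 °C
Reagents that add atoms: triisopropyl borate, CC(C)OB(OC(C)C)OC(C)C; water, O
Why: Bromine–lithium exchange, capture of the aryllithium by the borate and hydrolysis of the ate complex is the standard boronic acid synthesis; the chromene olefin is inert to n-BuLi at −78 °C and survives brief cold dilute acid.

Step 6
Reactants: 5 5,7-bis(prop-2-en-1-yloxy)-4H-chromen-4-one; 12 (2,2-dimethyl-2H-chromen-6-yl)boronic acid
Product: 13 (2S)-2-(2,2-dimethyl-2H-chromen-6-yl)-5,7-bis(prop-2-en-1-yloxy)chroman-4-one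
Conditions: [RhCl(C2H4)2]2 (1.5 mol %), (S)-MeO-F12-BIPHEP [(S)-6,6'-dimethoxy-2,2'-bis{bis(3,4,5-trifluorophenyl)phosphino}biphenyl, 3.3 mol %], aq. KOH (20 mol %), 12 (1.5 equiv), CH2Cl2/H2O, 25 °C
Reagents that add atoms: none
Why: Rhodium-catalysed asymmetric 1,4-addition of an arylboronic acid to a chromone (Hayashi–Miyaura reaction): transmetalation to an aryl–rhodium species of monovalent rhodium, enantioface-selective insertion of the C2=C3 bond and protonolysis of the oxa-π-allyl complex by water; the C2-symmetric (S)-bisphosphine shields one face of the bound enone so that the aryl group is delivered to give (2S), and the electron-poor phosphine allows room temperature, where the product neither ring-opens nor adds a second aryl group and the isolated allyl ether olefins should not compete with the enone.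

Step 7
Reactants: 13 (2S)-2-(2,2-dimethyl-2H-chromen-6-yl)-5,7-bis(prop-2-en-1-yloxy)chroman-4-one
Product: 17 (2S)-2-(2,2-dimethyl-2H-chromen-6-yl)-5,7-dihydroxy-6,8-di(prop-2-en-1-yl)chroman-4-one, via 6-allyl-7-allyloxy-5-hydroxy flavanone 14 (not isolated), via 8-allyl-5-allyloxy-7-hydroxy flavanone 15 (not isolated), via 6-allyl-5-allyloxy-7-hydroxy flavanone 16 (not isolated)
Conditions: 1,2-dichlorobenzene (degassed, dilute), 180 °C, sealed tube, Ar
Reagents that add atoms: none
Why: Each allyl aryl ether undergoes a concerted suprafacial (3,3) sigmatropic shift through a chair-like transition state to an ortho-cyclohexadienone that re-aromatises by enolisation; this is the thermal aromatic Claisen rearrangement, known for allyl ethers of flavonoids together with its Claisen–Cope extension. The 5-O-allyl group can reach only C6 because its other ortho carbon, C4a, is quaternary, whereas the 7-O-allyl group can reach C6 or C8, so the mono-rearranged phenols 14, 15 and 16 are all expected in the flask. From 14 the remaining 7-O-allyl group has only C8 left, from 15 the 5-O-allyl group has only C6 left, and from 16 the 5-O-allyl group enters the occupied C6 to give a 6,6-diallyl dienone that cannot enolise and passes one allyl group on to C8, para to O5, by a Cope shift. Because an unsubstituted allyl group is identical from either end, every sequence of one or two shifts delivers the same CH2–CH=CH2 chain and all paths converge on 17. No ring is closed and no stereocenter is created; the C6–CH2 and C8–CH2 bonds are the only skeletal bonds formed. The selectivity required is regiochemical and is secured by the substitution pattern itself: C4a is blocked, C6 and C8 are the only open carbons ortho or para to O5 and O7, and a shift from O7 toward C4a is a dead end that reverts. C2 takes no part, and the base-free, aprotic, oxygen-free medium is chosen so that the liberated phenols do not trigger retro-oxa-Michael opening of ring C, the one process that could erode its configuration.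

Step 8
Reactants: 17 (2S)-2-(2,2-dimethyl-2H-chromen-6-yl)-5,7-dihydroxy-6,8-di(prop-2-en-1-yl)chroman-4-one; 18 2-methylbut-2-ene
Product: 19 (2S)-2-(2,2-dimethyl-2H-chromen-6-yl)-5,7-dihydroxy-6,8-bis(3-methylbut-2-en-1-yl)chroman-4-one
Conditions: second-generation Grubbs catalyst (H2IMes)(PCy3)Cl2Ru=CHPh (10 mol %), 18 (large excess)/CH2Cl2, 40 °C, sealed tube
Reagents that add atoms: none
Why: Olefin cross-metathesis of terminal allylarenes with a trisubstituted olefin used in large excess exchanges each terminal CH2 for an isopropylidene unit with loss of propene; the chromene olefin is a cis-disubstituted, arene-conjugated double bond in an unstrained ring next to a quaternary carbon, so its ring-opening is non-productive, and the neutral conditions leave C2 and the free phenols untouched.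

## Compound list

1 | 2,4,6-trihydroxyacetophenone | CC(=O)c1c(O)cc(O)cc1O | starting material
2 | allyl bromide (3-bromoprop-1-ene) | C=CCBr | starting material
3 | 1-[2-hydroxy-4,6-bis(prop-2-en-1-yloxy)phenyl]ethan-1-one | CC(=O)c1c(O)cc(OCC=C)cc1OCC=C | intermediate
4 | (E)-3-(dimethylamino)-1-[2-hydroxy-4,6-bis(prop-2-en-1-yloxy)phenyl]prop-2-en-1-one | CN(C)/C=C/C(=O)c1c(O)cc(OCC=C)cc1OCC=C | intermediate (not isolated)
5 | 5,7-bis(prop-2-en-1-yloxy)-4H-chromen-4-one | O=c1ccoc2cc(OCC=C)cc(OCC=C)c12 | intermediate
6 | 4-bromophenol | Oc1ccc(Br)cc1 | starting material
7 | 3-chloro-3-methylbut-1-yne | C#CC(C)(C)Cl | starting material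
8 | 1-bromo-4-[(2-methylbut-3-yn-2-yl)oxy]benzene | C#CC(C)(C)Oc1ccc(Br)cc1 | intermediate
9 | 6-bromo-2,2-dimethyl-2H-chromene | CC1(C)C=Cc2cc(Br)ccc2O1 | intermediate
10 | (2,2-dimethyl-2H-chromen-6-yl)lithium | [Li]c1ccc2c(c1)C=CC(C)(C)O2 | intermediate (not isolated)
11 | lithium (2,2-dimethyl-2H-chromen-6-yl)tri(propan-2-yloxy)borate | [Li+].CC(C)O[B-](OC(C)C)(OC(C)C)c1ccc2c(c1)C=CC(C)(C)O2 | intermediate (not isolated)
12 | (2,2-dimethyl-2H-chromen-6-yl)boronic acid | OB(O)c1ccc2c(c1)C=CC(C)(C)O2 | intermediate
13 | (2S)-2-(2,2-dimethyl-2H-chromen-6-yl)-5,7-bis(prop-2-en-1-yloxy)chroman-4-one | C=CCOc1cc2c(c(OCC=C)c1)C(=O)C[C@@H](c1ccc3c(c1)C=CC(C)(C)O3)O2 | intermediate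
14 | (2S)-2-(2,2-dimethyl-2H-chromen-6-yl)-5-hydroxy-6-(prop-2-en-1-yl)-7-(prop-2-en-1-yloxy)chroman-4-one | C=CCOc1cc2c(c(O)c1CC=C)C(=O)C[C@@H](c1ccc3c(c1)C=CC(C)(C)O3)O2 | intermediate (not isolated)
15 | (2S)-2-(2,2-dimethyl-2H-chromen-6-yl)-7-hydroxy-8-(prop-2-en-1-yl)-5-(prop-2-en-1-yloxy)chroman-4-one | C=CCOc1cc(O)c(CC=C)c2c1C(=O)C[C@@H](c1ccc3c(c1)C=CC(C)(C)O3)O2 | intermediate (not isolated)
16 | (2S)-2-(2,2-dimethyl-2H-chromen-6-yl)-7-hydroxy-6-(prop-2-en-1-yl)-5-(prop-2-en-1-yloxy)chroman-4-one | C=CCOc1c(CC=C)c(O)cc2c1C(=O)C[C@@H](c1ccc3c(c1)C=CC(C)(C)O3)O2 | intermediate (not isolated)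
17 | (2S)-2-(2,2-dimethyl-2H-chromen-6-yl)-5,7-dihydroxy-6,8-di(prop-2-en-1-yl)chroman-4-one | C=CCc1c(O)c(CC=C)c2c(c1O)C(=O)C[C@@H](c1ccc3c(c1)C=CC(C)(C)O3)O2 | intermediate
18 | 2-methylbut-2-ene | CC=C(C)C | starting material
19 | (2S)-2-(2,2-dimethyl-2H-chromen-6-yl)-5,7-dihydroxy-6,8-bis(3-methylbut-2-en-1-yl)chroman-4-one | CC(C)=CCc1c(O)c(CC=C(C)C)c2c(c1O)C(=O)C[C@@H](c1ccc3c(c1)C=CC(C)(C)O3)O2 | target

## Step count and risk

Total step count: 8. Longest linear sequence: 6 steps (6 to 8 to 9 to 12 to 13 to 17 to 19, steps 3 to 8); the branch from 1 contributes 2 steps.

**Step 7 (key step).**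
- Most likely failure: loss of configurational purity at C2. At 180 °C, once phenols are set free, ring C can open by retro-oxa-Michael reaction and reclose. Less serious are an incomplete second migration and acid-type cyclisation of an ortho-allylphenol onto its own olefin. The optical purity of 17 should be compared with that of 13 before going on.
- Fallback: move the rearrangement to a stage that has no stereocenter.
  - Chromone 5 is heated in 1,2-dichlorobenzene at 180–190 °C to give 6,8-diallyl-5,7-dihydroxy-4H-chromen-4-one F1, by the same convergent double shift.
  - Both phenols are masked with MeOCH2Cl and NaH in DMF to give 6,8-diallyl-5,7-bis(methoxymethoxy)-4H-chromen-4-one F2.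
  - The rhodium-catalysed asymmetric 1,4-addition of 12 under the conditions of step 6 gives (2S)-6,8-diallyl-2-(2,2-dimethyl-2H-chromen-6-yl)-5,7-bis(methoxymethoxy)chroman-4-one F3.
  - Mild acetal cleavage (HCl, MeOH, 40 °C) returns to the route at 17.

**Step 6.**
- Most likely failure: slow insertion into the doubly donor-substituted chromone, whose carbonyl is shielded by the 5-alkoxy group. Protodeboronation of the electron-rich boronic acid would then outrun it. Coordination or isomerisation of the allyl ether olefins at rhodium, and erosion of enantiomeric purity by hydroxide-induced ring opening, are further risks.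
- Fallback: avoid conjugate addition altogether, setting out from 3 and 9.
  - Bromide 9 is converted by n-BuLi and DMF into 2,2-dimethyl-2H-chromene-6-carbaldehyde F4.
  - Claisen–Schmidt condensation of 3 with F4 (KOH, EtOH, rt) gives (E)-1-[2-hydroxy-4,6-bis(prop-2-en-1-yloxy)phenyl]-3-(2,2-dimethyl-2H-chromen-6-yl)prop-2-en-1-one F5.
  - Oxa-Michael cyclisation (NaOAc, EtOH, reflux) gives the racemic flavanone F6.
  - Preparative chromatography on a cellulose tris(3,5-dimethylphenylcarbamate) phase separates the enantiomers and returns to the route at 13. The (2R)-enantiomer F7 is recycled by base equilibration through F5.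

**Step 8.**
- Most likely failure: migration of the allyl double bond into conjugation by ruthenium hydride species, followed by metathesis to a chain shortened by one carbon. Also possible are incomplete exchange at the second, doubly flanked allyl group and catalyst loss through chelation by the neighbouring phenols.
- Fallback: run the metathesis on masked phenols, setting out from 17.
  - Et3SiOTf and 2,6-lutidine in CH2Cl2 give (2S)-6,8-diallyl-2-(2,2-dimethyl-2H-chromen-6-yl)-5,7-bis(triethylsilyloxy)chroman-4-one F8.
  - Cross-metathesis with 18 and the same ruthenium catalyst gives (2S)-2-(2,2-dimethyl-2H-chromen-6-yl)-6,8-bis(3-methylbut-2-en-1-yl)-5,7-bis(triethylsilyloxy)chroman-4-one F9.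
  - HF·pyridine in THF at 0 °C removes the silyl groups without base and returns to the route at 19.

**Step 1.**
- Most likely failure: C-allylation of the phloroglucinol ring and etherification of the chelated hydroxyl, competing with the wanted bis-O-allylation because the phenoxide is ambident.
- Fallback: replace phenoxide alkylation by Mitsunobu etherification. Compound 1 is treated with allyl alcohol, PPh3 and diisopropyl azodicarboxylate in THF, which forms the two aryl allyl ethers under neutral conditions without a free phenoxide and comes back to the route at 3. No new compound is made.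

## Further compounds

F1 | step 7 | 6,8-diallyl-5,7-dihydroxy-4H-chromen-4-one | O=c1ccoc2c(CC=C)c(O)c(CC=C)c(O)c12
F2 | step 7 | 6,8-diallyl-5,7-bis(methoxymethoxy)-4H-chromen-4-one | O=c1ccoc2c(CC=C)c(OCOC)c(CC=C)c(OCOC)c12
F3 | step 7 | (2S)-6,8-diallyl-2-(2,2-dimethyl-2H-chromen-6-yl)-5,7-bis(methoxymethoxy)chroman-4-one | C=CCc1c(OCOC)c(CC=C)c2c(c1OCOC)C(=O)C[C@@H](c1ccc3c(c1)C=CC(C)(C)O3)O2
F4 | step 6 | 2,2-dimethyl-2H-chromene-6-carbaldehyde | O=Cc1ccc2c(c1)C=CC(C)(C)O2
F5 | step 6 | (E)-1-[2-hydroxy-4,6-bis(prop-2-en-1-yloxy)phenyl]-3-(2,2-dimethyl-2H-chromen-6-yl)prop-2-en-1-one | C=CCOc1cc(O)c(C(=O)/C=C/c2ccc3c(c2)C=CC(C)(C)O3)c(OCC=C)c1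
F6 | step 6 | racemic 2-(2,2-dimethyl-2H-chromen-6-yl)-5,7-bis(prop-2-en-1-yloxy)chroman-4-one | C=CCOc1cc2c(c(OCC=C)c1)C(=O)CC(c1ccc3c(c1)C=CC(C)(C)O3)O2
F7 | step 6 | (2R)-2-(2,2-dimethyl-2H-chromen-6-yl)-5,7-bis(prop-2-en-1-yloxy)chroman-4-one | C=CCOc1cc2c(c(OCC=C)c1)C(=O)C[C@H](c1ccc3c(c1)C=CC(C)(C)O3)O2
F8 | step 8 | (2S)-6,8-diallyl-2-(2,2-dimethyl-2H-chromen-6-yl)-5,7-bis(triethylsilyloxy)chroman-4-one | C=CCc1c(O[Si](CC)(CC)CC)c(CC=C)c2c(c1O[Si](CC)(CC)CC)C(=O)C[C@@H](c1ccc3c(c1)C=CC(C)(C)O3)O2
F9 | step 8 | (2S)-2-(2,2-dimethyl-2H-chromen-6-yl)-6,8-bis(3-methylbut-2-en-1-yl)-5,7-bis(triethylsilyloxy)chroman-4-one | CC(C)=CCc1c(O[Si](CC)(CC)CC)c(CC=C(C)C)c2c(c1O[Si](CC)(CC)CC)C(=O)C[C@@H](c1ccc3c(c1)C=CC(C)(C)O3)O2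
F0 | step 1 | none | none
A1 | alternative 1 | 2,6-bis(3-methylbut-2-en-1-yl)-3-(triisopropylsilyloxy)-5-[2-(trimethylsilyl)ethoxy]phenol | Oc1c(CC=C(C)C)c(O[Si](C(C)C)(C(C)C)C(C)C)cc(OCC[Si](C)(C)C)c1CC=C(C)C
A2 | alternative 1 | 4-(3-methylbut-2-en-1-yl)-3-[2-(trimethylsilyl)ethoxy]cyclobut-2-en-1-one | O=C1C=C(OCC[Si](C)(C)C)C1CC=C(C)C
A3 | alternative 1 | triisopropyl[(5-methylhex-4-en-1-yn-1-yl)oxy]silane | CC(C)=CCC#CO[Si](C(C)C)(C(C)C)C(C)C
A4 | alternative 2 | (2S)-5,7-bis(tert-butyldimethylsilyloxy)-2-(2,2-dimethyl-2H-chromen-6-yl)-6,8-bis(3-methylbut-2-en-1-yl)chroman-4-one | CC(C)=CCc1c(O[Si](C)(C)C(C)(C)C)c(CC=C(C)C)c2c(c1O[Si](C)(C)C(C)(C)C)C(=O)C[C@@H](c1ccc3c(c1)C=CC(C)(C)O3)O2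
A5 | alternative 2 | (3S)-3-[3,5-bis(tert-butyldimethylsilyloxy)-2,4-bis(3-methylbut-2-en-1-yl)phenoxy]-3-(2,2-dimethyl-2H-chromen-6-yl)propanoic acid | CC(C)=CCc1c(O[Si](C)(C)C(C)(C)C)cc(O[C@@H](CC(=O)O)c2ccc3c(c2)C=CC(C)(C)O3)c(CC=C(C)C)c1O[Si](C)(C)C(C)(C)C
A6 | alternative 3 | (2S)-2-(2,2-dimethyl-2H-chromen-6-yl)-6,8-bis(3-methylbut-2-en-1-yl)-4-oxochroman-5,7-diyl diacetate | CC(C)=CCc1c(OC(C)=O)c(CC=C(C)C)c2c(c1OC(C)=O)C(=O)C[C@@H](c1ccc3c(c1)C=CC(C)(C)O3)O2
A7 | alternative 3 | 4-(2-diazoacetyl)-5-[(2,2-dimethyl-2H-chromen-6-yl)methoxy]-2,6-bis(3-methylbut-2-en-1-yl)-1,3-phenylene diacetate | CC(C)=CCc1c(OC(C)=O)c(CC=C(C)C)c(OCc2ccc3c(c2)C=CC(C)(C)O3)c(C(=O)C=[N+]=[N-])c1OC(C)=O
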